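The ratio of left-handed to right-handed product, taken over the four readings of each run, stands at 1.91 in the autumn run at 0 °C and at 0.794 in the midnight run at 30 °C.

| flask | left-handed substrate | right-handed substrate | solid reagent | temperature | remark | time |
|---|---|---|---|---|---|---|
| autumn | 28 mM | 28 mM | 2 equiv | 0 °C | run made earlier |  |
| midnight | 44 mM | 44 mM | 2 equiv | 30 °C | run made earlier |  |
| summer | 20 mM | 20 mM | 3 equiv | 0 °C | run made earlier |  |
| eta | 20 mM | 20 mM | 2.00 equiv | 55 °C |  | 10 min |
| gamma | 20 mM | 20 mM | 2.00 equiv | 30 °C |  | 10 min |
| epsilon | 20 mM | 20 mM | 2.00 equiv | 5 °C |  | 10 min |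

| run | time / min | left-handed product / % | right-handed product / % |
|---|---|---|---|
| autumn | 15.0 | 10.4 | 5.9 |
| autumn | 30.0 | 18.4 | 9.4 |
| autumn | 80.0 | 28.9 | 14.3 |
| autumn | 180 | 29.0 | 15.7 |
| midnight | 3.00 | 2.1 | 2.2 |
| midnight | 6.00 | 3.3 | 4.4 |
| midnight | 15.0 | 5.0 | 6.3 |
| midnight | 40.0 | 5.0 | 6.5 |
| summer | 25.0 | 18.1 | 9.4 |
| summer | 60.0 | 28.4 | 14.8 |
| summer | 120 | 30.6 | 15.9 |
| summer | 180 | 31.1 | 16.3 |

(each reading ± 0.3 percentage points)

- partner is single-handed; left-handed substrate and right-handed substrate are mirror images of each other, charged as a racemate, each of them at the stated concentration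
- solid, in amounts per volume of the solution: solid reagent
- at the start none of the solid reagent is in solution
- the handed part of partner does not stay in what it makes, so the products of the two hands are mirror images too

* which flask leads in share of left-handed product in all that became left-handed product or right-handed product ("all alike" within 1.5 percentage points) (eta / gamma / epsilon / all alike)
* share of left-handed product in all that became left-handed product or right-handed product, eta
* share of left-handed product in all that became left-handed product or right-handed product, gamma
* share of left-handed product in all that became left-handed product or right-handed product, epsilon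

Two chemists read these tables differently. The first takes the ratio for a selectivity factor, a quotient of two rate constants, so it should move with temperature and hold still during a run. The midnight run also differs in concentration, 44 mM against 28 mM, but the summer run at 0 °C with 20 mM reads 1.92, close to the autumn ratio. She divides the fall in the logarithm of the ratio by the change in reciprocal absolute temperature and multiplies by the gas constant. That gives 20.2 kJ mol⁻¹: the handedness gap, the extra activation energy of making right-handed product over making left-handed product.

The second treats each hand as a separate pool, as in plain kinetic resolution, so the left-handed substrate should drain faster and the share should sink as a run proceeds. Separate pools keep one number constant: the logarithm of what remains of one hand over that of the other. In the autumn run this number reads 1.86 at 15.0 min and 2.30 at 180 min, while the product ratio reads 1.76 and 1.85. The product ratio is the steadier of the two, so I side with the first chemist. Carrying the gap from the autumn ratio, I reckon a ratio of 0.431 for eta, which is a share of 30.1%, and a ratio of 1.63 for epsilon, which is a share of 62.0%. For gamma, at the temperature of the midnight run, I take the midnight ratio, which is a share of 44.3%.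

The forecast takes the same side, with 30% for eta, 44% for gamma and 62% for epsilon, so epsilon leads. It reasons that “it should depend on temperature, not on time or charge”.

The flasks give 27.5% for eta, 42.4% for gamma and 61.7% for epsilon, and epsilon leads.

    partner + left-handed substrate → left-handed product (k = 0.710 M⁻¹ s⁻¹, Ea = 37.0 kJ mol⁻¹)
    partner + right-handed substrate → right-handed product (k = 0.440 M⁻¹ s⁻¹, Ea = 59.0 kJ mol⁻¹)
    left-handed substrate ⇌ achiral form (K = 0.570, k = 0.120 s⁻¹, Ea = 67.0 kJ mol⁻¹, ΔH = −29.0 kJ mol⁻¹)
    right-handed substrate ⇌ achiral form (K = 0.570, k = 0.120 s⁻¹, Ea = 67.0 kJ mol⁻¹, ΔH = −29.0 kJ mol⁻¹)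
    solid reagent ⇌ partner, rate k5*(cs5 - [partner]) while solid is left; crystals form when [partner] > cs5 (solubility = 1.50 mM, k = 0.0150 s⁻¹)
    achiral form → decomposed reagent (k = 0.00260 s⁻¹, Ea = 84.0 kJ mol⁻¹)
    2 partner → homo dimer (k = 0.100 M⁻¹ s⁻¹, Ea = 62.0 kJ mol⁻¹)
    (constants at 5 °C)

Carried to the same flask as gamma, run at 15 °C, the handedness gap gives a ratio of 1.20, which is a share of 54.5%, and that flask gives 53.7%. Separate pools need capture by partner to outrun the turning of substrate into achiral form, but in gamma at 10.0 min the forward turning of right-handed substrate into achiral form runs 330 times as fast as its capture, which is dynamic kinetic resolution, and in gamma that exchange, both ways together, has a relaxation half-life of 0.0893 s by this step alone.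

The runs are calculated on assumed constants.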